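**Retrosynthetic overview**
- Target 37 ← cleavage of two silyl ethers ← ring B enal by oxidative 1,3-transposition of an isopropenyl carbinol; acetoxy-triene side chain ← directed aldol condensation of the ring A acetaldehyde arm with dienal 30 (from 6-methylhept-5-en-2-one and acrolein), then reduction and acetylation.
- Ring A CH–OH and the neighbouring CH ← silicon-tethered hydrosilylation from the ring B tertiary hydroxyl and Tamao oxidation; arm alcohol ← Fleming oxidation of a PhMe2Si group.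
- Key disconnection: the bond from the spiro carbon to the ring A carbinol carbon ← 1,5 C–H insertion of an alkylidene carbene (ketone 14 + lithiated Me3SiCHN2). The strategy rests on the quaternary spiro carbon shared by cyclopentane ring A and cyclohexane ring B, whose ring A carbinol CH lies cis to the ring B CH carrying the 3-hydroxypropyl chain: insertion into the ring B methine C–H with retention builds exactly this arrangement.
- Ring B comes from enone ketal 3 (asymmetric conjugate addition of a Grignard reagent with allylation of the enolate, then axial methyl addition). Ring order: ring B is present from the start, ring A is closed in step 10.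

Key step: step 10

Locants: compounds 4–15 use 1,4-dioxaspiro[4.5]decane numbering (C6 = CH with the silyloxypropyl chain, C7 = CH with the arm, C8 = methyl carbinol). Compounds 16–25 and 31–37 use spiro[4.5]decane numbering (C1 = ring A CH next to the spiro carbon, C2 = ring A carbon with the arm, C5 = spiro carbon, C6 = methyl carbinol, C9 = ring B carbonyl-level carbon, C10 = CH with the oxypropyl chain). In these, O1 is trans to the C2 substituent, C1 is cis to the C10 chain and to O6; absolute configuration as in the SMILES.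

Assumption: the (R,RP) ferrocenyl diphosphine of step 2 is taken to deliver the alkyl group to the enone face that gives (6S); the mirror-image ligand would be used if a correlation with a 3-alkylcyclohexanone of known configuration showed the opposite.

**Step 1**
Reactants: 1 (3-bromopropoxy)(tert-butyl)dimethylsilane
Product: 2 {3-[(tert-butyldimethylsilyl)oxy]propyl}magnesium bromide
Conditions: Mg turnings, I2 (crystal), Et2O, rt → reflux; used as the titrated solution
Reagents that add atoms: magnesium, [Mg]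
Why: Insertion of magnesium into the primary C–Br bond (Grignard formation) should give the functionalised alkylmagnesium bromide, the silyl ether being inert and the γ-siloxy group too poor a leaving group for 1,3-elimination.

**Step 2**
Reactants: 3 1,4-dioxaspiro[4.5]dec-6-en-8-one; 2 {3-[(tert-butyldimethylsilyl)oxy]propyl}magnesium bromide
Product: 5 (6S,7S)-7-allyl-6-{3-[(tert-butyldimethylsilyl)oxy]propyl}-1,4-dioxaspiro[4.5]decan-8-one, via magnesium enolate 4 (not isolated)
Conditions: CuBr·SMe2 (5 mol%), (RP)-1-[(R)-α-(dimethylamino)-2-(diphenylphosphino)benzyl]-2-(diphenylphosphino)ferrocene (6 mol%), Et2O, −40 °C, slow addition of 2; then allyl bromide, DMPU, −40 → 0 °C; aq. NH4Cl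
Reagents that add atoms: allyl bromide, C=CCBr
Why: Copper-catalysed asymmetric conjugate addition of the Grignard reagent with the chiral ferrocenyl diphosphine should set C6 under ligand control, and alkylation of the resulting magnesium enolate with allyl bromide in the presence of DMPU should place the allyl group at C7 anti to the new C6 chain, giving the trans ketone.

**Step 3**
Reactants: 5 (6S,7S)-7-allyl-6-{3-[(tert-butyldimethylsilyl)oxy]propyl}-1,4-dioxaspiro[4.5]decan-8-one
Product: 6 (6S,7S,8S)-7-allyl-6-{3-[(tert-butyldimethylsilyl)oxy]propyl}-8-methyl-1,4-dioxaspiro[4.5]decan-8-ol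
Conditions: MeAl(OC6H2-2,6-t-Bu2-4-Me)2 (3 equiv, from AlMe3 and 2,6-di-tert-butyl-4-methylphenol, PhMe, rt), −78 °C; MeLi (3 equiv), −78 °C; aq. NH4Cl
Reagents that add atoms: methyllithium, [Li]C
Why: The bulky aluminium aryloxide complexes the carbonyl oxygen from the equatorial side so that MeLi adds along the axial trajectory (amphiphilic carbonyl alkylation), which should give the axial methyl group cis to the equatorial C7 allyl group and an equatorial hydroxyl.

**Step 4**
Reactants: 6 (6S,7S,8S)-7-allyl-6-{3-[(tert-butyldimethylsilyl)oxy]propyl}-8-methyl-1,4-dioxaspiro[4.5]decan-8-ol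
Product: 7 (6S,7S,8S)-7-allyl-6-{3-[(tert-butyldimethylsilyl)oxy]propyl}-8-methyl-8-(trimethylsilyloxy)-1,4-dioxaspiro[4.5]decane
Conditions: 1-(trimethylsilyl)imidazole, CH2Cl2, rt
Reagents that add atoms: 1-(trimethylsilyl)imidazole, C[Si](C)(C)n1ccnc1
Why: Silylation with the powerful silyl donor should cap the hindered tertiary alcohol as a trimethylsilyl ether, chosen because it can later be removed by methanolysis without loss of the primary tert-butyldimethylsilyl ether.

**Step 5**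
Reactants: 7 (6S,7S,8S)-7-allyl-6-{3-[(tert-butyldimethylsilyl)oxy]propyl}-8-methyl-8-(trimethylsilyloxy)-1,4-dioxaspiro[4.5]decane
Product: 9 3-[(6S,7S,8S)-6-{3-[(tert-butyldimethylsilyl)oxy]propyl}-8-methyl-8-(trimethylsilyloxy)-1,4-dioxaspiro[4.5]decan-7-yl]propan-1-ol, via B-alkyl-9-borabicyclononane 8 (not isolated)
Conditions: 9-BBN, THF, 0 °C → rt; then 30% H2O2, aq. NaOAc, 0 °C → rt
Reagents that add atoms: hydrogen peroxide, OO
Why: Anti-Markovnikov hydroboration of the terminal alkene and buffered oxidation should give the primary alcohol without touching the silyl ethers or the ketal.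

**Step 6**
Reactants: 9 3-[(6S,7S,8S)-6-{3-[(tert-butyldimethylsilyl)oxy]propyl}-8-methyl-8-(trimethylsilyloxy)-1,4-dioxaspiro[4.5]decan-7-yl]propan-1-ol
Product: 10 3-[(6S,7S,8S)-6-{3-[(tert-butyldimethylsilyl)oxy]propyl}-8-methyl-8-(trimethylsilyloxy)-1,4-dioxaspiro[4.5]decan-7-yl]propanal
Conditions: (n-Pr4N)[RuO4] (5 mol%), N-methylmorpholine N-oxide, 4 Å sieves, CH2Cl2, rt
Reagents that add atoms: none
Why: The neutral Ley–Griffith oxidation should stop at the aldehyde and leave the acid-labile trimethylsilyl ether intact.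

**Step 7**
Reactants: 10 3-[(6S,7S,8S)-6-{3-[(tert-butyldimethylsilyl)oxy]propyl}-8-methyl-8-(trimethylsilyloxy)-1,4-dioxaspiro[4.5]decan-7-yl]propanal
Product: 11 5-[(6S,7S,8S)-6-{3-[(tert-butyldimethylsilyl)oxy]propyl}-8-methyl-8-(trimethylsilyloxy)-1,4-dioxaspiro[4.5]decan-7-yl]pent-1-en-3-ol (both carbinol epimers)
Conditions: CH2=CHMgBr, THF, −78 °C; aq. NH4Cl
Reagents that add atoms: vinylmagnesium bromide, C=C[Mg]Br
Why: Grignard 1,2-addition to the unhindered aldehyde should give the allylic alcohol, whose carbinol configuration is erased in the next step.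

**Step 8**
Reactants: 11 5-[(6S,7S,8S)-6-{3-[(tert-butyldimethylsilyl)oxy]propyl}-8-methyl-8-(trimethylsilyloxy)-1,4-dioxaspiro[4.5]decan-7-yl]pent-1-en-3-ol
Product: 12 5-[(6S,7S,8S)-6-{3-[(tert-butyldimethylsilyl)oxy]propyl}-8-methyl-8-(trimethylsilyloxy)-1,4-dioxaspiro[4.5]decan-7-yl]pent-1-en-3-one
Conditions: (n-Pr4N)[RuO4] (5 mol%), N-methylmorpholine N-oxide, 4 Å sieves, CH2Cl2, 0 °C → rt
Reagents that add atoms: none
Why: Ley–Griffith oxidation of the secondary allylic alcohol should give the vinyl ketone, which is used promptly.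

**Step 9**
Reactants: 12 5-[(6S,7S,8S)-6-{3-[(tert-butyldimethylsilyl)oxy]propyl}-8-methyl-8-(trimethylsilyloxy)-1,4-dioxaspiro[4.5]decan-7-yl]pent-1-en-3-one
Product: 14 1-(dimethylphenylsilyl)-5-[(6S,7S,8S)-6-{3-[(tert-butyldimethylsilyl)oxy]propyl}-8-methyl-8-(trimethylsilyloxy)-1,4-dioxaspiro[4.5]decan-7-yl]pentan-3-one, via pinacolboron enolate 13 (not isolated)
Conditions: PhMe2Si–B(pin), CuCl (5 mol%), 1,3-dimesitylimidazolium chloride (5 mol%), NaOt-Bu (10 mol%), THF, −78 → −20 °C; H2O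
Reagents that add atoms: (dimethylphenylsilyl)boronic acid pinacol ester, C[Si](C)(c1ccccc1)B1OC(C)(C)C(C)(C)O1
Why: Copper-catalysed conjugate silyl transfer from the silylboronate to the unhindered enone should give the β-silyl ketone, the PhMe2Si group being a masked hydroxyl that carries no reactive O–H or O–Si bond.

**Step 10**
Reactants: 14 1-(dimethylphenylsilyl)-5-[(6S,7S,8S)-6-{3-[(tert-butyldimethylsilyl)oxy]propyl}-8-methyl-8-(trimethylsilyloxy)-1,4-dioxaspiro[4.5]decan-7-yl]pentan-3-one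
Product: 16 9,9-(ethylenedioxy)-2-[2-(dimethylphenylsilyl)ethyl]-10-{3-[(tert-butyldimethylsilyl)oxy]propyl}-6-methyl-6-(trimethylsilyloxy)spiro[4.5]dec-1-ene, via alkylidene carbene 15 (not isolated)
Conditions: Me3SiCHN2 (1.5 equiv), n-BuLi (1.4 equiv), THF, −78 °C; add 14, −78 °C → rt; aq. NH4Cl
Reagents that add atoms: (trimethylsilyl)diazomethane, C[Si](C)(C)C=[N+]=[N-]
Why: Lithiated trimethylsilyldiazomethane adds to the ketone of 14, the adduct loses lithium trimethylsilanolate (Peterson-type elimination) to a diazoalkene and then N2 to give alkylidene carbene 15, whose carbenic carbon inserts in a concerted way into the C7–H bond five atoms away. The closest known reaction type is the alkylidene carbene 1,5 C–H insertion that converts dialkyl ketones into cyclopentenes. Ring A closes by this 1,5 insertion, which forms the bond between the spiro carbon and the future carbinol CH and leaves the C=C between that CH and the carbon bearing the silylethyl arm. The new quaternary spiro stereocentre is substrate-controlled, since insertion proceeds with retention at C7, whose configuration was fixed in step 2. The step needs site selectivity for this one methine, and the substrate secures it: it is the only C–H in a 1,5 relation to the carbene, the silylethyl arm has silicon at position 5, the silyl ethers lie too far away for O–Si insertion, and alkyl groups migrate too slowly for alkyne formation.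

**Step 11**
Reactants: 16 9,9-(ethylenedioxy)-2-[2-(dimethylphenylsilyl)ethyl]-10-{3-[(tert-butyldimethylsilyl)oxy]propyl}-6-methyl-6-(trimethylsilyloxy)spiro[4.5]dec-1-ene
Product: 17 9,9-(ethylenedioxy)-2-[2-(dimethylphenylsilyl)ethyl]-10-{3-[(tert-butyldimethylsilyl)oxy]propyl}-6-methylspiro[4.5]dec-1-en-6-ol
Conditions: K2CO3, MeOH, rt → 40 °C
Reagents that add atoms: none
Why: Base-catalysed methanolysis should cleave the trimethylsilyl ether while the primary tert-butyldimethylsilyl ether, the ketal and the C–Si bond are stable.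

**Step 12**
Reactants: 17 9,9-(ethylenedioxy)-2-[2-(dimethylphenylsilyl)ethyl]-10-{3-[(tert-butyldimethylsilyl)oxy]propyl}-6-methylspiro[4.5]dec-1-en-6-ol
Product: 18 9,9-(ethylenedioxy)-2-[2-(dimethylphenylsilyl)ethyl]-10-{3-[(tert-butyldimethylsilyl)oxy]propyl}-6-(dimethylsilyloxy)-6-methylspiro[4.5]dec-1-ene
Conditions: ClSiMe2H, Et3N, DMAP (cat.), CH2Cl2, 0 °C → rt; filtered and concentrated
Reagents that add atoms: chlorodimethylsilane, C[SiH](C)Cl
Why: The small chlorohydrosilane should silylate the hindered tertiary alcohol and install the Si–H tether on the face of ring A that carries C6.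

**Step 13**
Reactants: 18 9,9-(ethylenedioxy)-2-[2-(dimethylphenylsilyl)ethyl]-10-{3-[(tert-butyldimethylsilyl)oxy]propyl}-6-(dimethylsilyloxy)-6-methylspiro[4.5]dec-1-ene
Product: 20 9,9-(ethylenedioxy)-2-[2-(dimethylphenylsilyl)ethyl]-10-{3-[(tert-butyldimethylsilyl)oxy]propyl}-6-methylspiro[4.5]decane-1,6-diol, via oxasilolane 19 (not isolated)
Conditions: Pt2[(CH2=CHSiMe2)2O]3 (1 mol%), PhMe, 60 °C; then KF, KHCO3, 30% H2O2, THF/MeOH, 40 °C
Reagents that add atoms: hydrogen peroxide, OO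
Why: Platinum-catalysed intramolecular hydrosilylation of the homoallylic Si–H ether should close the five-membered oxasilolane (exo mode, silicon to the less substituted alkene carbon C1) by syn addition from the O6 face, so that Tamao oxidation with retention gives the C1 hydroxyl cis to O6 and the C2 hydrogen on the same face, the arm being trans to the new hydroxyl.

**Step 14**
Reactants: 20 9,9-(ethylenedioxy)-2-[2-(dimethylphenylsilyl)ethyl]-10-{3-[(tert-butyldimethylsilyl)oxy]propyl}-6-methylspiro[4.5]decane-1,6-diol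
Product: 21 9,9-(ethylenedioxy)-2-(2-hydroxyethyl)-10-{3-[(tert-butyldimethylsilyl)oxy]propyl}-6-methylspiro[4.5]decane-1,6-diol
Conditions: KBr, AcOOH, NaOAc, AcOH, 0 °C → rt
Reagents that add atoms: peracetic acid, CC(=O)OO
Why: Fleming oxidation (ipso-bromodesilylation of the phenyl group, then peracid-induced shift from silicon to oxygen) should turn the C–SiMe2Ph bond into the primary alcohol; it is placed here because the molecule holds no alkene and the ketone is still masked against Baeyer–Villiger oxidation.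

**Step 15**
Reactants: 21 9,9-(ethylenedioxy)-2-(2-hydroxyethyl)-10-{3-[(tert-butyldimethylsilyl)oxy]propyl}-6-methylspiro[4.5]decane-1,6-diol
Product: 22 1,6-dihydroxy-2-(2-hydroxyethyl)-10-{3-[(tert-butyldimethylsilyl)oxy]propyl}-6-methylspiro[4.5]decan-9-one
Conditions: pyridinium p-toluenesulfonate, acetone/H2O, 45 °C
Reagents that add atoms: water, O
Why: Mild acid-catalysed ketal hydrolysis should free the ring B ketone while the primary tert-butyldimethylsilyl ether survives and C10 is not enolised.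

**Step 16**
Reactants: 22 1,6-dihydroxy-2-(2-hydroxyethyl)-10-{3-[(tert-butyldimethylsilyl)oxy]propyl}-6-methylspiro[4.5]decan-9-one
Product: 23 2-(2-hydroxyethyl)-10-{3-[(tert-butyldimethylsilyl)oxy]propyl}-6-methyl-9-(prop-1-en-2-yl)spiro[4.5]decane-1,6,9-triol (C9 configuration unassigned)
Conditions: CH2=C(CH3)MgBr (6 equiv), CeCl3 (6 equiv), THF, −78 → 0 °C; aq. NH4Cl
Reagents that add atoms: isopropenylmagnesium bromide, CC(=C)[Mg]Br
Why: The organocerium reagent should add 1,2 to the hindered, enolisable ketone without epimerising C10 (three equivalents are spent on the hydroxyls); the C9 configuration is of no consequence because C9 becomes sp2 in step 24.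

**Step 17**
Reactants: 23 2-(2-hydroxyethyl)-10-{3-[(tert-butyldimethylsilyl)oxy]propyl}-6-methyl-9-(prop-1-en-2-yl)spiro[4.5]decane-1,6,9-triol
Product: 24 2-[10-{3-[(tert-butyldimethylsilyl)oxy]propyl}-1,6,9-trihydroxy-6-methyl-9-(prop-1-en-2-yl)spiro[4.5]decan-2-yl]acetaldehyde
Conditions: TEMPO (10 mol%), PhI(OAc)2, CH2Cl2, rt
Reagents that add atoms: none
Why: Oxoammonium (TEMPO) oxidation is selective for the primary alcohol over the hindered secondary and the tertiary alcohols, and the trans disposition of O1 and the C2 arm prevents lactol formation.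

**Step 18**
Reactants: 24 2-[10-{3-[(tert-butyldimethylsilyl)oxy]propyl}-1,6,9-trihydroxy-6-methyl-9-(prop-1-en-2-yl)spiro[4.5]decan-2-yl]acetaldehyde
Product: 25 2-[10-{3-[(tert-butyldimethylsilyl)oxy]propyl}-6,9-dihydroxy-6-methyl-9-(prop-1-en-2-yl)-1-(triethylsilyloxy)spiro[4.5]decan-2-yl]acetaldehyde
Conditions: Et3SiCl, imidazole, DMAP (cat.), DMF, rt
Reagents that add atoms: chlorotriethylsilane, CC[Si](Cl)(CC)CC
Why: Silylation should protect the secondary C1 hydroxyl against the later oxidation while the two tertiary alcohols do not react.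

**Step 19**
Reactants: 26 6-methylhept-5-en-2-one
Product: 28 6-methylhepta-1,5-dien-2-yl trifluoromethanesulfonate, via lithium enolate 27 (not isolated)
Conditions: LiN(i-Pr)2, THF, −78 °C; PhNTf2, −78 → 0 °C; aq. NH4Cl
Reagents that add atoms: N-phenylbis(trifluoromethanesulfonimide), O=S(=O)(N(c1ccccc1)S(=O)(=O)C(F)(F)F)C(F)(F)F
Why: Kinetic deprotonation of the methyl ketone at the methyl group and O-sulfonylation should give the terminal enol triflate.

**Step 20**
Reactants: 28 6-methylhepta-1,5-dien-2-yl trifluoromethanesulfonate; 29 acrolein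
Product: 30 (2E)-8-methyl-4-methylidenenona-2,7-dienal
Conditions: Pd(OAc)2 (5 mol%), n-Bu4NCl, NaHCO3, DMF, 40 °C
Reagents that add atoms: none
Why: The Heck reaction of the alkenyl triflate at the β-carbon of acrolein under phase-transfer conditions should give the (E)-dienal through syn insertion and syn β-hydride elimination.

**Step 21**
Reactants: 25 2-[10-{3-[(tert-butyldimethylsilyl)oxy]propyl}-6,9-dihydroxy-6-methyl-9-(prop-1-en-2-yl)-1-(triethylsilyloxy)spiro[4.5]decan-2-yl]acetaldehyde; 30 (2E)-8-methyl-4-methylidenenona-2,7-dienal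
Product: 33 (2E,4E)-10-methyl-6-methylidene-2-[10-{3-[(tert-butyldimethylsilyl)oxy]propyl}-6,9-dihydroxy-6-methyl-9-(prop-1-en-2-yl)-1-(triethylsilyloxy)spiro[4.5]decan-2-yl]undeca-2,4,9-trienal, via N-cyclohexyl imine 31 (not isolated), via β-hydroxy imine 32 (not isolated)
Conditions: c-C6H11NH2, 4 Å sieves, Et2O, rt; LiN(i-Pr)2 (3.3 equiv), THF, −78 → 0 °C; 30, −78 °C; aq. oxalic acid, THF, 0 °C → rt
Reagents that add atoms: water, O
Why: The lithiated N-cyclohexyl imine (Wittig directed aldol) should add 1,2 to the non-enolisable dienal, and hydrolysis with dehydration should give the conjugated enal as the E isomer (formyl trans to the dienyl chain), the thermodynamically preferred geometry of a 2-alkyl-2-enal.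

**Step 22**
Reactants: 33 (2E,4E)-10-methyl-6-methylidene-2-[10-{3-[(tert-butyldimethylsilyl)oxy]propyl}-6,9-dihydroxy-6-methyl-9-(prop-1-en-2-yl)-1-(triethylsilyloxy)spiro[4.5]decan-2-yl]undeca-2,4,9-trienal
Product: 34 (2E,4E)-10-methyl-6-methylidene-2-[10-{3-[(tert-butyldimethylsilyl)oxy]propyl}-6,9-dihydroxy-6-methyl-9-(prop-1-en-2-yl)-1-(triethylsilyloxy)spiro[4.5]decan-2-yl]undeca-2,4,9-trien-1-ol
Conditions: NaBH4, CeCl3·7H2O, MeOH, −20 °C
Reagents that add atoms: none
Why: Luche reduction should reduce the enal 1,2 to the primary allylic alcohol without touching the triene or the alkene geometry.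

**Step 23**
Reactants: 34 (2E,4E)-10-methyl-6-methylidene-2-[10-{3-[(tert-butyldimethylsilyl)oxy]propyl}-6,9-dihydroxy-6-methyl-9-(prop-1-en-2-yl)-1-(triethylsilyloxy)spiro[4.5]decan-2-yl]undeca-2,4,9-trien-1-ol
Product: 35 (2E,4E)-10-methyl-6-methylidene-2-[10-{3-[(tert-butyldimethylsilyl)oxy]propyl}-6,9-dihydroxy-6-methyl-9-(prop-1-en-2-yl)-1-(triethylsilyloxy)spiro[4.5]decan-2-yl]undeca-2,4,9-trien-1-yl acetate
Conditions: Ac2O, pyridine, DMAP (cat.), CH2Cl2, 0 °C
Reagents that add atoms: acetic anhydride, CC(=O)OC(C)=O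
Why: Acylation should take place only at the primary allylic alcohol, the two tertiary alcohols being inert at 0 °C.

**Step 24**
Reactants: 35 (2E,4E)-10-methyl-6-methylidene-2-[10-{3-[(tert-butyldimethylsilyl)oxy]propyl}-6,9-dihydroxy-6-methyl-9-(prop-1-en-2-yl)-1-(triethylsilyloxy)spiro[4.5]decan-2-yl]undeca-2,4,9-trien-1-yl acetate
Product: 36 (2E,4E)-10-methyl-6-methylidene-2-[10-{3-[(tert-butyldimethylsilyl)oxy]propyl}-6-hydroxy-6-methyl-9-[(Z)-1-oxopropan-2-ylidene]-1-(triethylsilyloxy)spiro[4.5]decan-2-yl]undeca-2,4,9-trien-1-yl acetate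
Conditions: (C5H5NH)[CrO3Cl] (3 equiv), 4 Å sieves, CH2Cl2, rt
Reagents that add atoms: pyridinium chlorochromate, [O-][Cr](=O)(=O)Cl.c1cc[nH+]cc1
Why: Oxidative 1,3-transposition of the tertiary allylic alcohol (Dauben–Babler oxidation: [3,3] shift of the chromate ester, then oxidation) should give the tetrasubstituted enal; the geometry with the formyl group syn to C10 is expected because the methyl group avoids the substituted C10 in the shift and the product then has only the formyl hydrogen facing C10.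

**Step 25**
Reactants: 36 (2E,4E)-10-methyl-6-methylidene-2-[10-{3-[(tert-butyldimethylsilyl)oxy]propyl}-6-hydroxy-6-methyl-9-[(Z)-1-oxopropan-2-ylidene]-1-(triethylsilyloxy)spiro[4.5]decan-2-yl]undeca-2,4,9-trien-1-yl acetate
Product: 37 CNP0204268.2
Conditions: HF·pyridine, pyridine, THF, 0 °C → rt
Reagents that add atoms: none
Why: Buffered fluoride should cleave the primary tert-butyldimethylsilyl and the secondary triethylsilyl ether without affecting the acetate, the enal or the triene.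

**Compound list**
1 | (3-bromopropoxy)(tert-butyl)dimethylsilane | CC(C)(C)[Si](C)(C)OCCCBr | starting material
2 | {3-[(tert-butyldimethylsilyl)oxy]propyl}magnesium bromide | CC(C)(C)[Si](C)(C)OCCC[Mg]Br | intermediate
3 | 1,4-dioxaspiro[4.5]dec-6-en-8-one | O=C1C=CC2(CC1)OCCO2 | starting material
4 | bromomagnesium C7=C8 enolate of (6S)-6-{3-[(tert-butyldimethylsilyl)oxy]propyl}-1,4-dioxaspiro[4.5]decan-8-one | Br[Mg]OC1=C[C@H](CCCO[Si](C)(C)C(C)(C)C)C2(CC1)OCCO2 | intermediate
5 | (6S,7S)-7-allyl-6-{3-[(tert-butyldimethylsilyl)oxy]propyl}-1,4-dioxaspiro[4.5]decan-8-one | C=CC[C@H]1[C@H](CCCO[Si](C)(C)C(C)(C)C)C2(CCC1=O)OCCO2 | intermediate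
6 | (6S,7S,8S)-7-allyl-6-{3-[(tert-butyldimethylsilyl)oxy]propyl}-8-methyl-1,4-dioxaspiro[4.5]decan-8-ol | C=CC[C@H]1[C@H](CCCO[Si](C)(C)C(C)(C)C)C2(CC[C@]1(C)O)OCCO2 | intermediate
7 | (6S,7S,8S)-7-allyl-6-{3-[(tert-butyldimethylsilyl)oxy]propyl}-8-methyl-8-(trimethylsilyloxy)-1,4-dioxaspiro[4.5]decane | C=CC[C@H]1[C@H](CCCO[Si](C)(C)C(C)(C)C)C2(CC[C@]1(C)O[Si](C)(C)C)OCCO2 | intermediate
8 | B-alkyl-9-borabicyclo[3.3.1]nonane from 7 (boron on the terminal carbon of the former allyl group) | C1CCC2CCCC1B2CCC[C@H]1[C@H](CCCO[Si](C)(C)C(C)(C)C)C2(CC[C@]1(C)O[Si](C)(C)C)OCCO2 | intermediate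
9 | 3-[(6S,7S,8S)-6-{3-[(tert-butyldimethylsilyl)oxy]propyl}-8-methyl-8-(trimethylsilyloxy)-1,4-dioxaspiro[4.5]decan-7-yl]propan-1-ol | OCCC[C@H]1[C@H](CCCO[Si](C)(C)C(C)(C)C)C2(CC[C@]1(C)O[Si](C)(C)C)OCCO2 | intermediate
10 | 3-[(6S,7S,8S)-6-{3-[(tert-butyldimethylsilyl)oxy]propyl}-8-methyl-8-(trimethylsilyloxy)-1,4-dioxaspiro[4.5]decan-7-yl]propanal | O=CCC[C@H]1[C@H](CCCO[Si](C)(C)C(C)(C)C)C2(CC[C@]1(C)O[Si](C)(C)C)OCCO2 | intermediate
11 | 5-[(6S,7S,8S)-6-{3-[(tert-butyldimethylsilyl)oxy]propyl}-8-methyl-8-(trimethylsilyloxy)-1,4-dioxaspiro[4.5]decan-7-yl]pent-1-en-3-ol (both carbinol epimers) | C=CC(O)CC[C@H]1[C@H](CCCO[Si](C)(C)C(C)(C)C)C2(CC[C@]1(C)O[Si](C)(C)C)OCCO2 | intermediate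
12 | 5-[(6S,7S,8S)-6-{3-[(tert-butyldimethylsilyl)oxy]propyl}-8-methyl-8-(trimethylsilyloxy)-1,4-dioxaspiro[4.5]decan-7-yl]pent-1-en-3-one | C=CC(=O)CC[C@H]1[C@H](CCCO[Si](C)(C)C(C)(C)C)C2(CC[C@]1(C)O[Si](C)(C)C)OCCO2 | intermediate
13 | pinacolboron enolate of 14 (O–B(pin) on C3 of the pentane chain, C3=C2 double bond) | CC1(C)OB(OC(=CC[Si](C)(C)c2ccccc2)CC[C@H]2[C@H](CCCO[Si](C)(C)C(C)(C)C)C3(CC[C@]2(C)O[Si](C)(C)C)OCCO3)OC1(C)C | intermediate
14 | 1-(dimethylphenylsilyl)-5-[(6S,7S,8S)-6-{3-[(tert-butyldimethylsilyl)oxy]propyl}-8-methyl-8-(trimethylsilyloxy)-1,4-dioxaspiro[4.5]decan-7-yl]pentan-3-one | C[Si](C)(c1ccccc1)CCC(=O)CC[C@H]1[C@H](CCCO[Si](C)(C)C(C)(C)C)C2(CC[C@]1(C)O[Si](C)(C)C)OCCO2 | intermediate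
15 | alkylidene carbene from 14 (C=O replaced by C=C: with a divalent terminal carbon) | [C]=C(CC[Si](C)(C)c1ccccc1)CC[C@H]1[C@H](CCCO[Si](C)(C)C(C)(C)C)C2(CC[C@]1(C)O[Si](C)(C)C)OCCO2 | intermediate
16 | 9,9-(ethylenedioxy)-2-[2-(dimethylphenylsilyl)ethyl]-10-{3-[(tert-butyldimethylsilyl)oxy]propyl}-6-methyl-6-(trimethylsilyloxy)spiro[4.5]dec-1-ene (C1 of ring A cis to the C10 chain and to O6) | C[Si](C)(c1ccccc1)CCC1=C[C@]2(CC1)[C@H](CCCO[Si](C)(C)C(C)(C)C)C3(CC[C@]2(C)O[Si](C)(C)C)OCCO3 | intermediate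
17 | 9,9-(ethylenedioxy)-2-[2-(dimethylphenylsilyl)ethyl]-10-{3-[(tert-butyldimethylsilyl)oxy]propyl}-6-methylspiro[4.5]dec-1-en-6-ol | C[Si](C)(c1ccccc1)CCC1=C[C@]2(CC1)[C@H](CCCO[Si](C)(C)C(C)(C)C)C3(CC[C@]2(C)O)OCCO3 | intermediate
18 | 9,9-(ethylenedioxy)-2-[2-(dimethylphenylsilyl)ethyl]-10-{3-[(tert-butyldimethylsilyl)oxy]propyl}-6-(dimethylsilyloxy)-6-methylspiro[4.5]dec-1-ene | C[Si](C)(c1ccccc1)CCC1=C[C@]2(CC1)[C@H](CCCO[Si](C)(C)C(C)(C)C)C3(CC[C@]2(C)O[SiH](C)C)OCCO3 | intermediate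
19 | oxasilolane: C1 and O6 of the spiro[4.5]decane bridged by SiMe2, H at C2 cis to silicon, arm at C2 trans | C[Si](C)(c1ccccc1)CC[C@@H]1CC[C@]2([C@H](CCCO[Si](C)(C)C(C)(C)C)C3(OCCO3)CC[C@]2(C)O4)[C@H]1[Si]4(C)C | intermediate
20 | 9,9-(ethylenedioxy)-2-[2-(dimethylphenylsilyl)ethyl]-10-{3-[(tert-butyldimethylsilyl)oxy]propyl}-6-methylspiro[4.5]decane-1,6-diol | C[Si](C)(c1ccccc1)CC[C@@H]1CC[C@]2([C@H](CCCO[Si](C)(C)C(C)(C)C)C3(OCCO3)CC[C@]2(C)O)[C@H]1O | intermediate
21 | 9,9-(ethylenedioxy)-2-(2-hydroxyethyl)-10-{3-[(tert-butyldimethylsilyl)oxy]propyl}-6-methylspiro[4.5]decane-1,6-diol | OCC[C@@H]1CC[C@]2([C@H](CCCO[Si](C)(C)C(C)(C)C)C3(OCCO3)CC[C@]2(C)O)[C@H]1O | intermediate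
22 | 1,6-dihydroxy-2-(2-hydroxyethyl)-10-{3-[(tert-butyldimethylsilyl)oxy]propyl}-6-methylspiro[4.5]decan-9-one | OCC[C@@H]1CC[C@]2([C@H](CCCO[Si](C)(C)C(C)(C)C)C(=O)CC[C@]2(C)O)[C@H]1O | intermediate
23 | 2-(2-hydroxyethyl)-10-{3-[(tert-butyldimethylsilyl)oxy]propyl}-6-methyl-9-(prop-1-en-2-yl)spiro[4.5]decane-1,6,9-triol (C9 unassigned) | OCC[C@@H]1CC[C@]2([C@H](CCCO[Si](C)(C)C(C)(C)C)C(O)(C(C)=C)CC[C@]2(C)O)[C@H]1O | intermediate
24 | 2-[10-{3-[(tert-butyldimethylsilyl)oxy]propyl}-1,6,9-trihydroxy-6-methyl-9-(prop-1-en-2-yl)spiro[4.5]decan-2-yl]acetaldehyde | O=CC[C@@H]1CC[C@]2([C@H](CCCO[Si](C)(C)C(C)(C)C)C(O)(C(C)=C)CC[C@]2(C)O)[C@H]1O | intermediate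
25 | 2-[10-{3-[(tert-butyldimethylsilyl)oxy]propyl}-6,9-dihydroxy-6-methyl-9-(prop-1-en-2-yl)-1-(triethylsilyloxy)spiro[4.5]decan-2-yl]acetaldehyde | O=CC[C@@H]1CC[C@]2([C@H](CCCO[Si](C)(C)C(C)(C)C)C(O)(C(C)=C)CC[C@]2(C)O)[C@H]1O[Si](CC)(CC)CC | intermediate
26 | 6-methylhept-5-en-2-one | CC(=O)CCC=C(C)C | starting material
27 | lithium 6-methylhepta-1,5-dien-2-olate | [Li]OC(=C)CCC=C(C)C | intermediate
28 | 6-methylhepta-1,5-dien-2-yl trifluoromethanesulfonate | C=C(OS(=O)(=O)C(F)(F)F)CCC=C(C)C | intermediate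
29 | acrolein | C=CC=O | starting material
30 | (2E)-8-methyl-4-methylidenenona-2,7-dienal | O=C/C=C/C(=C)CCC=C(C)C | intermediate
31 | N-cyclohexyl imine of 25 | C1CCCCC1N=CC[C@@H]2CC[C@]3([C@H](CCCO[Si](C)(C)C(C)(C)C)C(O)(C(C)=C)CC[C@]3(C)O)[C@H]2O[Si](CC)(CC)CC | intermediate
32 | β-hydroxy imine from 31 and 30 (new C–C bond at the carbon next to C2 of ring A; carbinol epimers) | C1CCCCC1N=CC(C(O)/C=C/C(=C)CCC=C(C)C)[C@@H]2CC[C@]3([C@H](CCCO[Si](C)(C)C(C)(C)C)C(O)(C(C)=C)CC[C@]3(C)O)[C@H]2O[Si](CC)(CC)CC | intermediate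
33 | (2E,4E)-10-methyl-6-methylidene-2-[10-{3-[(tert-butyldimethylsilyl)oxy]propyl}-6,9-dihydroxy-6-methyl-9-(prop-1-en-2-yl)-1-(triethylsilyloxy)spiro[4.5]decan-2-yl]undeca-2,4,9-trienal | C=C(/C=C/C=C(/C=O)[C@@H]1CC[C@]2([C@H](CCCO[Si](C)(C)C(C)(C)C)C(O)(C(C)=C)CC[C@]2(C)O)[C@H]1O[Si](CC)(CC)CC)CCC=C(C)C | intermediate
34 | the corresponding (2E,4E)-undeca-2,4,9-trien-1-ol | C=C(/C=C/C=C(/CO)[C@@H]1CC[C@]2([C@H](CCCO[Si](C)(C)C(C)(C)C)C(O)(C(C)=C)CC[C@]2(C)O)[C@H]1O[Si](CC)(CC)CC)CCC=C(C)C | intermediate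
35 | the corresponding (2E,4E)-undeca-2,4,9-trien-1-yl acetate | C=C(/C=C/C=C(/COC(C)=O)[C@@H]1CC[C@]2([C@H](CCCO[Si](C)(C)C(C)(C)C)C(O)(C(C)=C)CC[C@]2(C)O)[C@H]1O[Si](CC)(CC)CC)CCC=C(C)C | intermediate
36 | bis-silyl ether of the target: 1-O-triethylsilyl, propyl O-tert-butyldimethylsilyl, ring B (Z)-1-oxopropan-2-ylidene at C9 (formyl syn to C10) | C=C(/C=C/C=C(/COC(C)=O)[C@@H]1CC[C@]2([C@H](CCCO[Si](C)(C)C(C)(C)C)/C(=C(/C)C=O)CC[C@]2(C)O)[C@H]1O[Si](CC)(CC)CC)CCC=C(C)C | intermediate
37 | CNP0204268.2 | C=C(/C=C/C=C(/COC(C)=O)[C@@H]1CC[C@]2([C@H](CCCO)/C(=C(/C)C=O)CC[C@]2(C)O)[C@H]1O)CCC=C(C)C | target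

**Step count and risks**
Total: 25 steps. Longest linear sequence: 23 steps (steps 1–18 and 21–25, from 1); the dienal branch is 2 steps (19–20).

Steps most likely to fail:

1. Step 10. The basic lithiated diazo reagent may enolise the dialkyl ketone or add too slowly, so that ketone returns and little carbene forms. Fallback: from 14, Wittig chloromethylenation with Ph3P=CHCl (from (chloromethyl)triphenylphosphonium chloride and NaN(SiMe3)2, THF) would give the chloroalkene F1. Treatment of this with KN(SiMe3)2 in Et2O at rt effects α-elimination to the same alkylidene carbene, which should insert into the C7–H bond as before and return the route to 16.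

2. Step 21. The acidic hydrolysis may not dehydrate the aldol cleanly and may strip the triethylsilyl ether or ionise the tertiary allylic alcohol; conjugate addition to the dienal is also possible. Fallback: from 25, Pinnick oxidation (NaClO2, NaH2PO4, 2-methylbut-2-ene) would give the carboxylic acid F2, and Me3SiCHN2 in MeOH/PhMe the methyl ester F3. Aldol addition of its lithium enolate (LiN(i-Pr)2, 3.3 equiv, THF, −78 °C) to 30 would give the β-hydroxy ester F4. Acetylation of the new secondary hydroxyl (Ac2O, pyridine, DMAP, 0 °C) gives the β-acetoxy ester F5, and elimination with DBU in PhMe the (2E)-trienoate F6. Reduction with i-Bu2AlH (CH2Cl2, −78 °C) returns the route to 34 without any acidic step.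

3. Step 24. The [3,3] shift may give poor control of the tetrasubstituted alkene geometry, and the acidic oxidant may damage the triene. Fallback: from 35, 1,3-transposition catalysed by Ph3SiOReO3 (Et2O, 0 °C) would give the primary allylic alcohol F7; its unwanted geometric isomer is separated and re-equilibrated with the same catalyst. Oxidation with MnO2 (CH2Cl2, rt), which is selective for the allylic alcohol and does not change the geometry, returns the route to 36.

**Further compounds**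
F1 | step 10 | chloroalkene: 14 with C=O replaced by C=CHCl (both geometric isomers) | ClC=C(CC[Si](C)(C)c1ccccc1)CC[C@H]1[C@H](CCCO[Si](C)(C)C(C)(C)C)C2(CC[C@]1(C)O[Si](C)(C)C)OCCO2
F2 | step 21 | carboxylic acid: 25 with CHO replaced by CO2H | OC(=O)C[C@@H]1CC[C@]2([C@H](CCCO[Si](C)(C)C(C)(C)C)C(O)(C(C)=C)CC[C@]2(C)O)[C@H]1O[Si](CC)(CC)CC
F3 | step 21 | methyl ester of F2 | COC(=O)C[C@@H]1CC[C@]2([C@H](CCCO[Si](C)(C)C(C)(C)C)C(O)(C(C)=C)CC[C@]2(C)O)[C@H]1O[Si](CC)(CC)CC
F4 | step 21 | β-hydroxy ester from F3 and 30 (epimers at the two new centres) | COC(=O)C(C(O)/C=C/C(=C)CCC=C(C)C)[C@@H]1CC[C@]2([C@H](CCCO[Si](C)(C)C(C)(C)C)C(O)(C(C)=C)CC[C@]2(C)O)[C@H]1O[Si](CC)(CC)CC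
F5 | step 21 | β-acetoxy ester from F4 | COC(=O)C(C(OC(C)=O)/C=C/C(=C)CCC=C(C)C)[C@@H]1CC[C@]2([C@H](CCCO[Si](C)(C)C(C)(C)C)C(O)(C(C)=C)CC[C@]2(C)O)[C@H]1O[Si](CC)(CC)CC
F6 | step 21 | methyl (2E,4E)-trienoate corresponding to 33 | C=C(/C=C/C=C(/C(=O)OC)[C@@H]1CC[C@]2([C@H](CCCO[Si](C)(C)C(C)(C)C)C(O)(C(C)=C)CC[C@]2(C)O)[C@H]1O[Si](CC)(CC)CC)CCC=C(C)C
F7 | step 24 | ring B primary allylic alcohol: 36 with CHO replaced by CH2OH (CH2OH syn to C10) | C=C(/C=C/C=C(/COC(C)=O)[C@@H]1CC[C@]2([C@H](CCCO[Si](C)(C)C(C)(C)C)/C(=C(/C)CO)CC[C@]2(C)O)[C@H]1O[Si](CC)(CC)CC)CCC=C(C)C
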